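## Retrosynthetic overview

1. Target 16 ⇐ dibenzyl ether 15 by O-debenzylation (last step).
2. 15 ⇐ enaminone 5 + quinone monoketal 12 (C3–C1' bond). 12 ionises to the aryl enolonium ion 13, so the phenol ortho carbon, normally a nucleophile, is the electrophile for the nucleophilic enaminone α-carbon. Ring C closes in the same flask.
3. 12 ⇐ phenol 10 (oxidative ketalisation) ⇐ dihydrocoumarin 7 + MeMgBr ⇐ arylpropanoic acid 6 (oxidative lactonisation).
4. 5 ⇐ phloroacetophenone 1 (dibenzylation, then DMF-DMA).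
5. Ring order: rings A and B are bought as arenes (1 and 6). A temporary lactone ring is made in step 3 and opened in step 4. The pyranone ring C is formed last, in step 6.

Assumption: the target has no stereocentre (it is achiral), so no stereocontrol is needed; the only stereo-elements on the way are E-enaminone double bonds, which disappear in step 6.

## Route

Step 1
Reactants: 1 2',4',6'-trihydroxyacetophenone (phloroacetophenone, dried); 2 benzyl bromide
Product: 3 1-[2,4-bis(benzyloxy)-6-hydroxyphenyl]ethan-1-one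
Conditions: BnBr (2.1 equiv), K2CO3 (2.2 equiv), DMF, rt, 16 h
Reagents that add atoms: benzyl bromide, BrCc1ccccc1
Why: Williamson ether synthesis; the 4-OH and one ortho OH are alkylated, while the last ortho OH stays hydrogen-bonded to the ketone and is much less nucleophilic, so 2.1 equiv of BnBr stops at the dibenzyl ether.

Step 2
Reactants: 3 1-[2,4-bis(benzyloxy)-6-hydroxyphenyl]ethan-1-one; 4 N,N-dimethylformamide dimethyl acetal
Product: 5 (E)-1-[2,4-bis(benzyloxy)-6-hydroxyphenyl]-3-(dimethylamino)prop-2-en-1-one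
Conditions: DMF-DMA (3 equiv), toluene, 95 °C, 3 h
Reagents that add atoms: N,N-dimethylformamide dimethyl acetal, COC(OC)N(C)C
Why: Enaminone formation by condensation of the methyl ketone with an amide acetal; the chelated phenol is not methylated and the push–pull alkene forms as the thermodynamic E isomer.

Step 3
Reactants: 6 3-(2,3-dimethoxyphenyl)propanoic acid
Product: 7 5,6-dimethoxy-3,4-dihydro-2H-chromen-2-one
Conditions: PhI(OCOCF3)2 (1.2 equiv), BF3·OEt2 (1.5 equiv), TFA/CH2Cl2, 0 °C → rt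
Reagents that add atoms: none
Why: Hypervalent-iodine oxidative C–O lactonisation of an electron-rich 3-arylpropanoic acid (arene radical cation / spirolactone pathway); the only free ortho position, para to the 3-OMe group, takes the carboxylate oxygen to give the dihydrocoumarin.

Step 4
Reactants: 7 5,6-dimethoxy-3,4-dihydro-2H-chromen-2-one; 8 methylmagnesium bromide
Product: 10 2-(3-hydroxy-3-methylbutyl)-3,4-dimethoxyphenol, via methyl ketone 9 (not isolated)
Conditions: MeMgBr (3.5 equiv), THF, 0 °C → rt; then H2O/aq NH4Cl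
Reagents that add atoms: methylmagnesium bromide, C[Mg]Br
Why: Double Grignard addition to a lactone; the first addition opens the aryl ester to the phenoxide and ketone 9, the second gives the tertiary alkoxide, and a near-neutral quench avoids acid-mediated chroman formation.

Step 5
Reactants: 10 2-(3-hydroxy-3-methylbutyl)-3,4-dimethoxyphenol; 11 methanol
Product: 12 2-(3-hydroxy-3-methylbutyl)-3,4,4-trimethoxycyclohexa-2,5-dien-1-one
Conditions: PhI(OAc)2 (1.1 equiv), MeOH, 0 °C, 30 min; NaHCO3 work-up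
Reagents that add atoms: methanol, CO
Why: Oxidative dearomatisation of a p-methoxyphenol with a λ3-iodane; methanol adds at the para carbon that already carries OMe, giving the quinone monoketal.

Step 6
Reactants: 5 (E)-1-[2,4-bis(benzyloxy)-6-hydroxyphenyl]-3-(dimethylamino)prop-2-en-1-one; 12 2-(3-hydroxy-3-methylbutyl)-3,4,4-trimethoxycyclohexa-2,5-dien-1-one (1.3 equiv)
Product: 15 5,7-bis(benzyloxy)-3-[2-hydroxy-3-(3-hydroxy-3-methylbutyl)-4,5-dimethoxyphenyl]-4H-chromen-4-one, via aryl enolonium ion 13 (not isolated), via C-arylated enaminone 14 (not isolated)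
Conditions: C6F5CO2H (1.2 equiv), (CF3)2CHOH/CH2Cl2 1:1, 4 Å MS, −20 °C → rt; NaHCO3 work-up
Reagents that add atoms: none
Why: Proposed new method: the acid/fluoroalcohol medium ionises ketal 12 (loss of MeOH) to the oxocarbenium/phenoxenium ion 13, whose carbon α to the dienone C=O (the ortho carbon of the parent phenol) is electrophilic, i.e. an aryl enolonium equivalent; the nucleophilic α-carbon of enaminone 5 attacks the only unsubstituted α-position (the other carries the side chain), tautomerisation gives 14, and the chelated ring-A phenol then closes 6-endo on the β-carbon with loss of Me2NH (closure through the ring-B oxygen would be 5-endo-trig on the planar push–pull system); the closest known reactions are the Brønsted acid/fluoroalcohol coupling of quinone monoacetals with arenes and alkenes at the carbon α to the carbonyl, and the domino α-functionalisation/chromone annulation of o-hydroxyaryl enaminones with electrophiles.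

Step 7
Reactants: 15 5,7-bis(benzyloxy)-3-[2-hydroxy-3-(3-hydroxy-3-methylbutyl)-4,5-dimethoxyphenyl]-4H-chromen-4-one
Product: 16 5,7-dihydroxy-3-[2-hydroxy-3-(3-hydroxy-3-methylbutyl)-4,5-dimethoxyphenyl]-4H-chromen-4-one
Conditions: H2 (1 atm), 10% Pd/C, EtOAc/MeOH, rt, stopped after 2 equiv H2
Reagents that add atoms: none
Why: Catalytic hydrogenolysis of benzyl aryl ethers under neutral conditions, which spares the methyl ethers, the chromone C2=C3 bond and the tertiary alcohol (acid would cyclise it onto the 2'-OH).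

## Compound list

1 | 2',4',6'-trihydroxyacetophenone | CC(=O)c1c(O)cc(O)cc1O | starting material
2 | benzyl bromide | BrCc1ccccc1 | starting material
3 | 1-[2,4-bis(benzyloxy)-6-hydroxyphenyl]ethan-1-one | CC(=O)c1c(O)cc(OCc2ccccc2)cc1OCc1ccccc1 | intermediate
4 | N,N-dimethylformamide dimethyl acetal | COC(OC)N(C)C | starting material
5 | (E)-1-[2,4-bis(benzyloxy)-6-hydroxyphenyl]-3-(dimethylamino)prop-2-en-1-one | CN(C)/C=C/C(=O)c1c(O)cc(OCc2ccccc2)cc1OCc1ccccc1 | intermediate
6 | 3-(2,3-dimethoxyphenyl)propanoic acid | COc1cccc(CCC(=O)O)c1OC | starting material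
7 | 5,6-dimethoxy-3,4-dihydro-2H-chromen-2-one | COc1ccc2OC(=O)CCc2c1OC | intermediate
8 | methylmagnesium bromide | C[Mg]Br | starting material
9 | 4-(6-hydroxy-2,3-dimethoxyphenyl)butan-2-one (present as its magnesium phenoxide) | CC(=O)CCc1c(O)ccc(OC)c1OC | intermediate (not isolated)
10 | 2-(3-hydroxy-3-methylbutyl)-3,4-dimethoxyphenol | COc1ccc(O)c(CCC(C)(C)O)c1OC | intermediate
11 | methanol | CO | starting material
12 | 2-(3-hydroxy-3-methylbutyl)-3,4,4-trimethoxycyclohexa-2,5-dien-1-one | COC1=C(CCC(C)(C)O)C(=O)C=CC1(OC)OC | intermediate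
13 | [3-(3-hydroxy-3-methylbutyl)-2-methoxy-4-oxocyclohexa-2,5-dien-1-ylidene](methyl)oxonium (counter-ion pentafluorobenzoate) | COC1=C(CCC(C)(C)O)C(=O)C=CC1=[O+]C | intermediate (not isolated)
14 | (E)-1-[2,4-bis(benzyloxy)-6-hydroxyphenyl]-3-(dimethylamino)-2-[2-hydroxy-3-(3-hydroxy-3-methylbutyl)-4,5-dimethoxyphenyl]prop-2-en-1-one | CN(C)/C=C(/C(=O)c1c(O)cc(OCc2ccccc2)cc1OCc1ccccc1)c1cc(OC)c(OC)c(CCC(C)(C)O)c1O | intermediate (not isolated)
15 | 5,7-bis(benzyloxy)-3-[2-hydroxy-3-(3-hydroxy-3-methylbutyl)-4,5-dimethoxyphenyl]-4H-chromen-4-one | COc1cc(-c2coc3cc(OCc4ccccc4)cc(OCc4ccccc4)c3c2=O)c(O)c(CCC(C)(C)O)c1OC | intermediate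
16 | 5,7-dihydroxy-3-[2-hydroxy-3-(3-hydroxy-3-methylbutyl)-4,5-dimethoxyphenyl]-4H-chromen-4-one | COc1cc(-c2coc3cc(O)cc(O)c3c2=O)c(O)c(CCC(C)(C)O)c1OC | target

## Step count and risks

Total steps: 7 (convergent: steps 1–2 and steps 3–5 run in parallel).
Longest linear sequence: 5 steps (6 → 7 → 10 → 12 → 15 → 16).

**Step 6 (most likely to fail).** The union is untested. Possible failures are closure through the ring-B oxygen to a 3-aroylbenzofuran, attack of 13 on the electron-rich ring A, and acid-induced cyclisation of the tertiary alcohol onto the 2'-OH to a 2,2-dimethylchroman. The fallback makes the same C3–C1' bond by Suzuki–Miyaura coupling with the 2'-oxygen masked. It sets out from 5 and 10 and comes back to the route at 16. Enaminone 5 with I2 (CHCl3, rt) gives 5,7-bis(benzyloxy)-3-iodo-4H-chromen-4-one F1. Phenol 10 is brominated ortho to the OH (NBS, CH2Cl2, −78 → 0 °C) to 6-bromo-2-(3-hydroxy-3-methylbutyl)-3,4-dimethoxyphenol F2. This is benzylated (BnBr, K2CO3, DMF) to 4-[2-(benzyloxy)-3-bromo-5,6-dimethoxyphenyl]-2-methylbutan-2-ol F3 and borylated (B2pin2, PdCl2(dppf), KOAc, dioxane, 90 °C) to 4-[2-(benzyloxy)-5,6-dimethoxy-3-(4,4,5,5-tetramethyl-1,3,2-dioxaborolan-2-yl)phenyl]-2-methylbutan-2-ol F4. Coupling of F1 and F4 (Pd(PPh3)4, K2CO3, DME/H2O, 80 °C) gives 5,7-bis(benzyloxy)-3-[2-(benzyloxy)-3-(3-hydroxy-3-methylbutyl)-4,5-dimethoxyphenyl]-4H-chromen-4-one F5, and hydrogenolysis as in step 7 gives 16.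

**Step 3.** The oxidative lactonisation rests on analogy with other alkoxy-substituted arylpropanoic acids; over-oxidation to quinones or low conversion is possible. The fallback sets out from 6 and comes back at 7. Intramolecular Friedel–Crafts acylation (Eaton's reagent, 50 °C) closes at the only free ortho position to give 4,5-dimethoxy-2,3-dihydro-1H-inden-1-one F6. Baeyer–Villiger oxidation (mCPBA, cat. TFA, CH2Cl2, rt), with migration of the electron-rich aryl group, then gives lactone 7.

**Step 7.** Hydrogenolysis may also reduce the chromone C2=C3 bond to the isoflavanone. The fallback replaces benzyl by allyl, which is removed by Pd(0) allyl transfer without hydrogen or acid. It sets out from 1 (and uses 12) and comes back at 16. Compound 1 with allyl bromide (2.1 equiv, K2CO3, acetone, reflux) gives 1-[2-hydroxy-4,6-bis(prop-2-en-1-yloxy)phenyl]ethan-1-one F7. DMF-DMA (toluene, 95 °C) gives (E)-3-(dimethylamino)-1-[2-hydroxy-4,6-bis(prop-2-en-1-yloxy)phenyl]prop-2-en-1-one F8. Union of F8 with 12 under the step 6 conditions gives 3-[2-hydroxy-3-(3-hydroxy-3-methylbutyl)-4,5-dimethoxyphenyl]-5,7-bis(prop-2-en-1-yloxy)-4H-chromen-4-one F9. Pd(PPh3)4 (5 mol %) and morpholine in THF at rt then give 16.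

## Further compounds

F1 | step 6 | 5,7-bis(benzyloxy)-3-iodo-4H-chromen-4-one | O=c1c(I)coc2cc(OCc3ccccc3)cc(OCc3ccccc3)c12
F2 | step 6 | 6-bromo-2-(3-hydroxy-3-methylbutyl)-3,4-dimethoxyphenol | COc1cc(Br)c(O)c(CCC(C)(C)O)c1OC
F3 | step 6 | 4-[2-(benzyloxy)-3-bromo-5,6-dimethoxyphenyl]-2-methylbutan-2-ol | COc1cc(Br)c(OCc2ccccc2)c(CCC(C)(C)O)c1OC
F4 | step 6 | 4-[2-(benzyloxy)-5,6-dimethoxy-3-(4,4,5,5-tetramethyl-1,3,2-dioxaborolan-2-yl)phenyl]-2-methylbutan-2-ol | COc1cc(B2OC(C)(C)C(C)(C)O2)c(OCc2ccccc2)c(CCC(C)(C)O)c1OC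
F5 | step 6 | 5,7-bis(benzyloxy)-3-[2-(benzyloxy)-3-(3-hydroxy-3-methylbutyl)-4,5-dimethoxyphenyl]-4H-chromen-4-one | COc1cc(-c2coc3cc(OCc4ccccc4)cc(OCc4ccccc4)c3c2=O)c(OCc2ccccc2)c(CCC(C)(C)O)c1OC
F6 | step 3 | 4,5-dimethoxy-2,3-dihydro-1H-inden-1-one | COc1ccc2C(=O)CCc2c1OC
F7 | step 7 | 1-[2-hydroxy-4,6-bis(prop-2-en-1-yloxy)phenyl]ethan-1-one | CC(=O)c1c(O)cc(OCC=C)cc1OCC=C
F8 | step 7 | (E)-3-(dimethylamino)-1-[2-hydroxy-4,6-bis(prop-2-en-1-yloxy)phenyl]prop-2-en-1-one | CN(C)/C=C/C(=O)c1c(O)cc(OCC=C)cc1OCC=C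
F9 | step 7 | 3-[2-hydroxy-3-(3-hydroxy-3-methylbutyl)-4,5-dimethoxyphenyl]-5,7-bis(prop-2-en-1-yloxy)-4H-chromen-4-one | COc1cc(-c2coc3cc(OCC=C)cc(OCC=C)c3c2=O)c(O)c(CCC(C)(C)O)c1OC
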